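**Retrosynthetic overview**
1. Ring letters: A–O–B(–G)–O–C–O–D(–O–E–H)(–O–F–J). G, H and J are the C-linked 2,4,6-trihydroxyphenyl rings, and E–H and F–J are identical. The last step is global O-demethylation of the docosamethyl ether.
2. Each aryl ether is cut so that the 2,6-dioxygenated (hindered) ring is the phenol and the other ring carries the halide. A/O–B is an Ullmann coupling (last ether). C/O–D is the Ullmann union of the two halves. B/O–C, D/O–E and D/O–F are SNAr reactions on fluorobenzaldehydes.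
3. Each formyl group first activates its fluoride(s). A Baeyer–Villiger oxidation then turns it into the phenol needed for the next ether bond.
4. Biaryl bonds: E–H (= F–J) comes from oxidative homocoupling of lithiated 1,3,5-trimethoxybenzene, and B–G from a Suzuki coupling.
5. No ring is built. The nine purchased benzene rings are joined in this order: E–H/F–J, then D; separately B–G, then C; then C–D; ring A last.

Assumption: the SMILES has no stereocentre and no biaryl axis is stereogenic (each 2,4,6-trioxygenated ring is symmetric about its axis), so the target is achiral and no step sets stereochemistry; all starting materials, including 4-fluoro-2,6-dimethoxybenzaldehyde, are taken as catalogue items.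

**Step 1**
Reactants: 1 1,3,5-trimethoxybenzene (two molecules per product)
Product: 3 2,2',4,4',6,6'-hexamethoxybiphenyl, via 2,4,6-trimethoxyphenyllithium 2 (not isolated)
Conditions: n-BuLi (1.05 equiv), THF, 0 °C → rt; then anhydrous FeCl3 (1.1 equiv), −78 °C → rt
Reagents that add atoms: none
Why: Directed ortho-lithiation between two methoxy groups followed by one-electron oxidation of the aryllithium by FeCl3 (oxidative homocoupling of an organolithium) forms the tetra-ortho-methoxy biaryl bond only at the metalated carbon.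

**Step 2**
Reactants: 3 2,2',4,4',6,6'-hexamethoxybiphenyl
Product: 6 2,2',4,4',6,6'-hexamethoxybiphenyl-3-ol, via 3-lithiohexamethoxybiphenyl 4 (not isolated), via lithium aryltrimethoxyborate 5 (not isolated)
Conditions: n-BuLi (1.0 equiv), TMEDA, THF, 0 °C → rt; B(OMe)3, −78 °C → rt; AcOH, 30% aq H2O2, 0 °C → rt
Reagents that add atoms: hydrogen peroxide, OO
Why: The four ring hydrogens are equivalent and each lies between two OMe groups, so one equivalent of base gives mainly the monolithio species (directed ortho-metalation, unreacted 3 recycled), which is converted to the phenol by borylation and peroxide oxidation with aryl shift from boron to oxygen.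

**Step 3**
Reactants: 6 2,2',4,4',6,6'-hexamethoxybiphenyl-3-ol (2.2 equiv); 7 2,6-difluoro-4-methoxybenzaldehyde
Product: 9 4-methoxy-2,6-bis[(2,2',4,4',6,6'-hexamethoxybiphenyl-3-yl)oxy]benzaldehyde, via monoaryloxy fluoroaldehyde 8 (not isolated)
Conditions: Cs2CO3 (3 equiv), degassed DMSO, 120 °C, argon
Reagents that add atoms: none
Why: Twofold nucleophilic aromatic substitution (SNAr) works because both fluorides are ortho to the formyl acceptor, each has only H as its other neighbour, and the hindered but very electron-rich caesium phenoxide attacks there by addition–elimination.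

**Step 4**
Reactants: 9 4-methoxy-2,6-bis[(2,2',4,4',6,6'-hexamethoxybiphenyl-3-yl)oxy]benzaldehyde
Product: 11 4-methoxy-2,6-bis[(2,2',4,4',6,6'-hexamethoxybiphenyl-3-yl)oxy]phenol, via aryl formate 10 (not isolated)
Conditions: mCPBA (1.2 equiv), CH2Cl2, 0 °C → rt; aq NaHCO3 wash; then K2CO3 (0.2 equiv), degassed MeOH, rt
Reagents that add atoms: mCPBA (3-chloroperoxybenzoic acid), OOC(=O)c1cccc(Cl)c1
Why: In this Baeyer–Villiger (Dakin-type) oxidation the 2,4,6-trioxygenated aryl group migrates much faster than H and faster than the peracid attacks the other rings, and catalytic carbonate in methanol transesterifies the formate to the free phenol of ring D.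

**Step 5**
Reactants: 12 4-fluoro-2,6-dimethoxybenzaldehyde
Product: 13 3-bromo-4-fluoro-2,6-dimethoxybenzaldehyde
Conditions: NBS (1.05 equiv), MeCN, 0 °C → rt
Reagents that add atoms: N-bromosuccinimide, BrN1C(=O)CCC1=O
Why: In this electrophilic aromatic bromination C3 and C5 are equivalent, ortho/para to both methoxy groups and meta to the formyl group, and the first bromine slows a second substitution.

**Step 6**
Reactants: 13 3-bromo-4-fluoro-2,6-dimethoxybenzaldehyde; 14 2,4,6-trimethoxyphenylboronic acid (2 equiv)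
Product: 15 6-fluoro-2,2',4,4',6'-pentamethoxybiphenyl-3-carbaldehyde
Conditions: Pd(OAc)2 (5 mol %), SPhos (10 mol %), K3PO4 (3 equiv), toluene/H2O 10:1, 100 °C
Reagents that add atoms: none
Why: In this Suzuki–Miyaura coupling the bulky electron-rich SPhos lets zerovalent palladium insert into the hindered C–Br bond and speeds reductive elimination to the fully ortho-substituted biaryl ahead of protodeboronation of 14, while C–F and CHO stay untouched.

**Step 7**
Reactants: 15 6-fluoro-2,2',4,4',6'-pentamethoxybiphenyl-3-carbaldehyde; 16 4-bromo-2,6-dimethoxyphenol (1.5 equiv)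
Product: 17 6-(4-bromo-2,6-dimethoxyphenoxy)-2,2',4,4',6'-pentamethoxybiphenyl-3-carbaldehyde
Conditions: Cs2CO3 (2 equiv), degassed DMSO, 130 °C, argon
Reagents that add atoms: none
Why: This SNAr displaces the fluoride para to the formyl group, and because the conditions are metal-free the unactivated aryl bromide of ring C survives as the handle for the union.

**Step 8**
Reactants: 17 6-(4-bromo-2,6-dimethoxyphenoxy)-2,2',4,4',6'-pentamethoxybiphenyl-3-carbaldehyde (1.3 equiv); 11 4-methoxy-2,6-bis[(2,2',4,4',6,6'-hexamethoxybiphenyl-3-yl)oxy]phenol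
Product: 18 6-[4-(4-methoxy-2,6-bis{(2,2',4,4',6,6'-hexamethoxybiphenyl-3-yl)oxy}phenoxy)-2,6-dimethoxyphenoxy]-2,2',4,4',6'-pentamethoxybiphenyl-3-carbaldehyde (rings B to J, CHO where ring A will be attached)
Conditions: CuI (30 mol %), picolinic acid (60 mol %), K3PO4 (2 equiv), degassed DMSO, 105 °C, argon
Reagents that add atoms: none
Why: In this ligand-accelerated Ullmann diaryl ether coupling the bromide has two ortho hydrogens so only the phenol partner is hindered, which picolinate-bound monovalent copper tolerates, and only cross-coupling is possible because 17 has no OH and 11 no halide.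

**Step 9**
Reactants: 18 octa-ring aldehyde
Product: 20 6-[4-(4-methoxy-2,6-bis{(2,2',4,4',6,6'-hexamethoxybiphenyl-3-yl)oxy}phenoxy)-2,6-dimethoxyphenoxy]-2,2',4,4',6'-pentamethoxybiphenyl-3-ol, via aryl formate 19 (not isolated)
Conditions: mCPBA (1.2 equiv), CH2Cl2, 0 °C → rt; aq NaHCO3 wash; then K2CO3 (0.2 equiv), degassed MeOH, rt
Reagents that add atoms: mCPBA (3-chloroperoxybenzoic acid), OOC(=O)c1cccc(Cl)c1
Why: As in step 4, the Baeyer–Villiger oxidation is fast because the formyl group sits on a 2,4,6-trioxygenated ring whose migration gives the formate, and mild methanolysis then frees the phenol of ring B.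

**Step 10**
Reactants: 20 octa-ring phenol; 21 1-iodo-3,5-dimethoxybenzene (3 equiv)
Product: 22 docosa-O-methyl ether of the target (all 22 OH as OMe)
Conditions: CuI (20 mol %), picolinic acid (40 mol %), K3PO4 (2 equiv), degassed DMSO, 90 °C, argon
Reagents that add atoms: none
Why: This Ullmann diaryl ether coupling pairs a 2,6-dimethoxyphenol with a small, unhindered aryl iodide used in excess, and the substrate carries no other halide or free OH.

**Step 11**
Reactants: 22 docosa-O-methyl ether of the target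
Product: 24 CNP0117322.0 (target), via docosakis(dibromoboryl) ether 23 (not isolated)
Conditions: BBr3 (66 equiv, 1 M in CH2Cl2), CH2Cl2, −78 °C → rt, 48 h, argon; then ice/H2O; EtOAc extraction; Sephadex LH-20 (MeOH), argon
Reagents that add atoms: none
Why: In this Lewis-acid aryl methyl ether cleavage each OMe oxygen binds boron and bromide attacks the methyl carbon (SN2), the diaryl ether and biaryl bonds offer no sp3 carbon and survive, and hydrolysis of the boron aryloxides frees the 22 phenols.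

**Compound list**
1 | 1,3,5-trimethoxybenzene | COc1cc(OC)cc(OC)c1 | starting material
2 | 2,4,6-trimethoxyphenyllithium (not isolated) | COc1cc(OC)c([Li])c(OC)c1 | intermediate
3 | 2,2',4,4',6,6'-hexamethoxybiphenyl | COc1cc(OC)c(-c2c(OC)cc(OC)cc2OC)c(OC)c1 | intermediate
4 | 3-lithio-2,2',4,4',6,6'-hexamethoxybiphenyl (not isolated) | [Li]c1c(OC)cc(OC)c(-c2c(OC)cc(OC)cc2OC)c1OC | intermediate
5 | lithium (2,2',4,4',6,6'-hexamethoxybiphenyl-3-yl)trimethoxyborate (not isolated) | [Li+].CO[B-](OC)(OC)c1c(OC)cc(OC)c(-c2c(OC)cc(OC)cc2OC)c1OC | intermediate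
6 | 2,2',4,4',6,6'-hexamethoxybiphenyl-3-ol | Oc1c(OC)cc(OC)c(-c2c(OC)cc(OC)cc2OC)c1OC | intermediate
7 | 2,6-difluoro-4-methoxybenzaldehyde | COc1cc(F)c(C=O)c(F)c1 | starting material
8 | 2-fluoro-4-methoxy-6-[(2,2',4,4',6,6'-hexamethoxybiphenyl-3-yl)oxy]benzaldehyde (not isolated) | COc1cc(F)c(C=O)c(Oc2c(OC)cc(OC)c(-c3c(OC)cc(OC)cc3OC)c2OC)c1 | intermediate
9 | 4-methoxy-2,6-bis[(2,2',4,4',6,6'-hexamethoxybiphenyl-3-yl)oxy]benzaldehyde | COc1cc(Oc2c(OC)cc(OC)c(-c3c(OC)cc(OC)cc3OC)c2OC)c(C=O)c(Oc2c(OC)cc(OC)c(-c3c(OC)cc(OC)cc3OC)c2OC)c1 | intermediate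
10 | 4-methoxy-2,6-bis[(2,2',4,4',6,6'-hexamethoxybiphenyl-3-yl)oxy]phenyl formate (not isolated) | COc1cc(Oc2c(OC)cc(OC)c(-c3c(OC)cc(OC)cc3OC)c2OC)c(OC=O)c(Oc2c(OC)cc(OC)c(-c3c(OC)cc(OC)cc3OC)c2OC)c1 | intermediate
11 | 4-methoxy-2,6-bis[(2,2',4,4',6,6'-hexamethoxybiphenyl-3-yl)oxy]phenol | COc1cc(Oc2c(OC)cc(OC)c(-c3c(OC)cc(OC)cc3OC)c2OC)c(O)c(Oc2c(OC)cc(OC)c(-c3c(OC)cc(OC)cc3OC)c2OC)c1 | intermediate
12 | 4-fluoro-2,6-dimethoxybenzaldehyde | COc1cc(F)cc(OC)c1C=O | starting material
13 | 3-bromo-4-fluoro-2,6-dimethoxybenzaldehyde | COc1cc(F)c(Br)c(OC)c1C=O | intermediate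
14 | 2,4,6-trimethoxyphenylboronic acid | COc1cc(OC)c(B(O)O)c(OC)c1 | starting material
15 | 6-fluoro-2,2',4,4',6'-pentamethoxybiphenyl-3-carbaldehyde | COc1cc(F)c(-c2c(OC)cc(OC)cc2OC)c(OC)c1C=O | intermediate
16 | 4-bromo-2,6-dimethoxyphenol | COc1cc(Br)cc(OC)c1O | starting material
17 | 6-(4-bromo-2,6-dimethoxyphenoxy)-2,2',4,4',6'-pentamethoxybiphenyl-3-carbaldehyde | COc1cc(Oc2c(OC)cc(Br)cc2OC)c(-c2c(OC)cc(OC)cc2OC)c(OC)c1C=O | intermediate
18 | octa-ring aldehyde (rings B to J, all OH as OMe, CHO on ring B para to the O–C ether) | COc1cc(Oc2c(OC)cc(Oc3c(Oc4c(OC)cc(OC)c(-c5c(OC)cc(OC)cc5OC)c4OC)cc(OC)cc3Oc3c(OC)cc(OC)c(-c4c(OC)cc(OC)cc4OC)c3OC)cc2OC)c(-c2c(OC)cc(OC)cc2OC)c(OC)c1C=O | intermediate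
19 | octa-ring aryl formate (OCHO in place of CHO of 18, not isolated) | COc1cc(Oc2c(OC)cc(Oc3c(Oc4c(OC)cc(OC)c(-c5c(OC)cc(OC)cc5OC)c4OC)cc(OC)cc3Oc3c(OC)cc(OC)c(-c4c(OC)cc(OC)cc4OC)c3OC)cc2OC)c(-c2c(OC)cc(OC)cc2OC)c(OC)c1OC=O | intermediate
20 | octa-ring phenol (OH in place of CHO of 18) | COc1cc(Oc2c(OC)cc(Oc3c(Oc4c(OC)cc(OC)c(-c5c(OC)cc(OC)cc5OC)c4OC)cc(OC)cc3Oc3c(OC)cc(OC)c(-c4c(OC)cc(OC)cc4OC)c3OC)cc2OC)c(-c2c(OC)cc(OC)cc2OC)c(OC)c1O | intermediate
21 | 1-iodo-3,5-dimethoxybenzene | COc1cc(I)cc(OC)c1 | starting material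
22 | docosa-O-methyl ether of the target | COc1cc(OC)cc(Oc2c(OC)cc(Oc3c(OC)cc(Oc4c(Oc5c(OC)cc(OC)c(-c6c(OC)cc(OC)cc6OC)c5OC)cc(OC)cc4Oc4c(OC)cc(OC)c(-c5c(OC)cc(OC)cc5OC)c4OC)cc3OC)c(-c3c(OC)cc(OC)cc3OC)c2OC)c1 | intermediate
23 | docosakis(dibromoboryl) ether of the target (idealised boron aryloxide, not isolated) | BrB(Br)Oc1cc(OB(Br)Br)cc(Oc2c(OB(Br)Br)cc(Oc3c(OB(Br)Br)cc(Oc4c(Oc5c(OB(Br)Br)cc(OB(Br)Br)c(-c6c(OB(Br)Br)cc(OB(Br)Br)cc6OB(Br)Br)c5OB(Br)Br)cc(OB(Br)Br)cc4Oc4c(OB(Br)Br)cc(OB(Br)Br)c(-c5c(OB(Br)Br)cc(OB(Br)Br)cc5OB(Br)Br)c4OB(Br)Br)cc3OB(Br)Br)c(-c3c(OB(Br)Br)cc(OB(Br)Br)cc3OB(Br)Br)c2OB(Br)Br)c1 | intermediate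
24 | CNP0117322.0 (C54H38O27, achiral) | Oc1cc(O)cc(Oc2c(O)cc(Oc3c(O)cc(Oc4c(Oc5c(O)cc(O)c(-c6c(O)cc(O)cc6O)c5O)cc(O)cc4Oc4c(O)cc(O)c(-c5c(O)cc(O)cc5O)c4O)cc3O)c(-c3c(O)cc(O)cc3O)c2O)c1 | target

**Totals**
Total step count: 11 (steps 1–4 make the D/E/F/H/J half, steps 5–7 the B/C/G half, steps 8–11 follow the union).
Longest linear sequence: 8 steps (1, 2, 3, 4, 8, 9, 10, 11).

**Three steps most likely to fail**

Step 7 (SNAr beside the fully ortho-substituted biaryl). The two ortho methoxy groups of ring G shield both faces of the C–F carbon, and the nucleophile is itself a 2,6-dimethoxyphenoxide.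
- The fallback reverses the order of the two bond formations and sets out from 12 and 16.
- SNAr on the unhindered fluoride of 12 (Cs2CO3, DMSO, 90 °C) gives 4-(4-bromo-2,6-dimethoxyphenoxy)-2,6-dimethoxybenzaldehyde F1.
- NIS with catalytic CF3CO2H in MeCN iodinates ring B, which has three ortho/para oxygen donors against two on the brominated ring C. This gives 4-(4-bromo-2,6-dimethoxyphenoxy)-3-iodo-2,6-dimethoxybenzaldehyde F2.
- Compound 2, made from 1 as in step 1, is transmetalated with ZnCl2 to (2,4,6-trimethoxyphenyl)zinc chloride F3.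
- A Negishi coupling (Pd2(dba)3, RuPhos, THF, 25–40 °C) takes place at the C–I bond, into which zerovalent palladium inserts far faster than into C–Br. It comes back to the route at 17, and steps 5 and 6 fall away.

Step 8 (copper coupling of two large halves through a phenol flanked by two bulky aryloxy groups). If it stalls or only debrominates 17, the fallback replaces copper catalysis by the SNAr/Baeyer–Villiger sequence. It sets out from 11 and 12.
- SNAr (Cs2CO3, DMSO, 100 °C) on the unhindered, formyl-activated fluoride gives 4-[4-methoxy-2,6-bis(2,2',4,4',6,6'-hexamethoxybiphenyl-3-yloxy)phenoxy]-2,6-dimethoxybenzaldehyde F4.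
- mCPBA in CH2Cl2 gives 4-[4-methoxy-2,6-bis(2,2',4,4',6,6'-hexamethoxybiphenyl-3-yloxy)phenoxy]-2,6-dimethoxyphenyl formate F5.
- Catalytic K2CO3 in MeOH converts this to 4-[4-methoxy-2,6-bis(2,2',4,4',6,6'-hexamethoxybiphenyl-3-yloxy)phenoxy]-2,6-dimethoxyphenol F6.
- The reacting oxygen of F6 has the same local environment as that of 16. SNAr on the fluoride 15 (Cs2CO3, DMSO, 130 °C) comes back to the route at 18, and 16 and 17 are no longer needed.

Step 11 (22-fold demethylation and isolation of a very polar, air-sensitive polyphenol). The fallback derivatises before purification and sets out from 22.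
- After the BBr3 treatment and hydrolysis, the crude phenol mixture is not chromatographed. It is acetylated at once (Ac2O, pyridine, DMAP cat., rt) to the docosaacetate of the target F7.
- F7 is stable in air, runs on ordinary silica gel, and separates from congeners that still carry a methyl group. Those congeners go back into BBr3.
- Transesterification of pure F7 (NaOMe cat., degassed MeOH, 0 °C, argon, then acidic ion-exchange resin) comes back to the route at 24.

**Further compounds**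
F1 | step 7 | 4-(4-bromo-2,6-dimethoxyphenoxy)-2,6-dimethoxybenzaldehyde | COc1cc(Oc2c(OC)cc(Br)cc2OC)cc(OC)c1C=O
F2 | step 7 | 4-(4-bromo-2,6-dimethoxyphenoxy)-3-iodo-2,6-dimethoxybenzaldehyde | COc1cc(Oc2c(OC)cc(Br)cc2OC)c(I)c(OC)c1C=O
F3 | step 7 | (2,4,6-trimethoxyphenyl)zinc chloride | COc1cc(OC)c([Zn]Cl)c(OC)c1
F4 | step 8 | 4-[4-methoxy-2,6-bis(2,2',4,4',6,6'-hexamethoxybiphenyl-3-yloxy)phenoxy]-2,6-dimethoxybenzaldehyde | COc1cc(Oc2c(Oc3c(OC)cc(OC)c(-c4c(OC)cc(OC)cc4OC)c3OC)cc(OC)cc2Oc2c(OC)cc(OC)c(-c3c(OC)cc(OC)cc3OC)c2OC)cc(OC)c1C=O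
F5 | step 8 | 4-[4-methoxy-2,6-bis(2,2',4,4',6,6'-hexamethoxybiphenyl-3-yloxy)phenoxy]-2,6-dimethoxyphenyl formate | COc1cc(Oc2c(Oc3c(OC)cc(OC)c(-c4c(OC)cc(OC)cc4OC)c3OC)cc(OC)cc2Oc2c(OC)cc(OC)c(-c3c(OC)cc(OC)cc3OC)c2OC)cc(OC)c1OC=O
F6 | step 8 | 4-[4-methoxy-2,6-bis(2,2',4,4',6,6'-hexamethoxybiphenyl-3-yloxy)phenoxy]-2,6-dimethoxyphenol | COc1cc(Oc2c(Oc3c(OC)cc(OC)c(-c4c(OC)cc(OC)cc4OC)c3OC)cc(OC)cc2Oc2c(OC)cc(OC)c(-c3c(OC)cc(OC)cc3OC)c2OC)cc(OC)c1O
F7 | step 11 | docosaacetate of the target | CC(=O)Oc1cc(OC(C)=O)cc(Oc2c(OC(C)=O)cc(Oc3c(OC(C)=O)cc(Oc4c(Oc5c(OC(C)=O)cc(OC(C)=O)c(-c6c(OC(C)=O)cc(OC(C)=O)cc6OC(C)=O)c5OC(C)=O)cc(OC(C)=O)cc4Oc4c(OC(C)=O)cc(OC(C)=O)c(-c5c(OC(C)=O)cc(OC(C)=O)cc5OC(C)=O)c4OC(C)=O)cc3OC(C)=O)c(-c3c(OC(C)=O)cc(OC(C)=O)cc3OC(C)=O)c2OC(C)=O)c1
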